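## Structural features

The target is a daucane-type bicyclo[5.3.0]decane. Cyclopentane ring A (C1–C5) and cycloheptane ring B (C1, C5–C10) share the C1–C5 bond and are trans-fused (1β-methyl, 5α-H). Seven stereocentres sit on ten ring atoms: quaternary C1 lies between C5 and C10, C5 lies between the tertiary carbinol C4 (4β-OH, 4α-isopropyl) and C6, and the three oxygenated positions of ring B (6-isovalerate, 8,9-epoxide, 10-acetate) are all α. In the locants used here the configuration is 1S,4R,5S,6S,8R,9S,10S. The fragile groups are the trisubstituted epoxide next to the acetate, the two different esters beside a free tertiary alcohol, and, at the ketone oxidation level, the 4-hydroxy-6-oxo (aldol) relationship, which can dehydrate or cleave by retro-aldol reaction. The real difficulty is threefold: the quaternary C1 between two stereocentres, telling C4, C6 and C10 apart, and placing the 10-oxygen trans to the adjacent angular methyl group. The key step exploits the fact that C6 and C10 are both oxygenated and are bonded to the two ring-fusion atoms. A C6–C10 bond would contract ring B to a cyclobutane (C1, C5, C6, C10) fused between ring A and a C6–C10 cyclopentane, which is an enone–enediol photoadduct; cutting that diol bond returns ring B with carbonyls at C6 and C10. The adduct has five stereocentres (C8 becomes stereogenic as well), of which only C1 reaches the target unchanged; its rigid cup shape is used here to set C4, and its C8 configuration to steer a later elimination.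

## Logic of the disconnections

22 is cut at the acetyl C–O bond on C10, giving 21. The free 10-hydroxyl is needed one step earlier as a directing group, so the acetate goes on last. The forward acylation must distinguish a secondary from a hindered tertiary alcohol.

21 is cut at the two oxirane C–O bonds (C8–O, C9–O), giving 20. The cis relation of epoxide and 10-oxygen is the retron of a hydroxyl-directed epoxidation, and two stereocentres disappear. The forward step must be steered by the allylic hydroxyl alone.

20 is traced through 17 to 16: the C9–O bond is re-formed (double bond moved from C8=C9 to the C9/C10 oxirane), then C9–O and C10–O are cut. The reason is C10: its oxygen is trans to the C1 methyl, which is what electrophilic attack on a C9=C10 alkene anti to that methyl should give, and the opposite of hydride addition to a C10 ketone. The forward steps need α-face epoxidation and an epoxide-to-allylic-alcohol shift; the shift can only go towards C8 because C1 has no hydrogen.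

16 is related to 14 through 15 by exchanging C10–H for C10=O. A C10 ketone is what a glycol cleavage delivers. Forward, enolisation can only go towards C9.

14 is cut at the isovalerate C–O bond on C6, giving 13. The ester is placed early so that no protecting group is needed at C6. The forward step relies on secondary-over-tertiary selectivity.

13 loses its C6–H bond to give 12, and 12 is related to its C5 epimer 11. C6 is derived from C4 by internal hydride delivery and C5 by equilibration, so two stereocentres are removed. 11 has the cis fusion that a cyclobutane precursor must give.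

In 11 the carbonyl carbons C6 and C10 are joined retrosynthetically, giving 10. The flexible seven-membered ring becomes a cis-cyclobutane-1,2-diol in a rigid tricycle and the (2+2) retron appears. The forward cleavage must not meet a ketone β to a free cyclobutanol, which is why C4 is already a carbinol in 10.

10 is traced to 9 (C3–H and two O–H bonds), 9 to 8 (C3–O, C4–O), 8 to 7 (C4–isopropyl bond) and 7 to 6. The 4-oxygen must be cis to the C1 methyl; on the cup-shaped tricycle reagents arrive from the convex face, so oxygen, not isopropyl, must be the group delivered last. The forward steps need C3-selective enolisation, a secondary-alkyl cross-coupling, convex-face epoxidation and hydride attack at C3.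

6 is cut at C1–C10 and C5–C6, giving 4 and 5. One ring, two skeletal bonds and the quaternary centre are removed, and twelve of fifteen skeletal carbons come from two simple five-membered rings. The forward step needs enantioface selection at the enone, cis-anti-cis closure and an alkene that tolerates the Lewis acid.

4 is cut at its two acyl C–O bonds to 2 (through 3), and 2 at the C–C bond between its oxygenated carbons and at the Si–O bonds, giving 1. The bond made here is the one broken between 10 and 11, so the ester carbons of 1 become C6 and C10. 1 is symmetric, so there is no selectivity demand.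

## Other disconnections considered

Alternative 1: The cut is the ring-fusion bond C1–C5, with C6 and C10 as the alkene termini of dienol A1. Cp2ZrBu2 (from Cp2ZrCl2 and BuLi) would couple the two alkenes of the alkoxide of A1 to a zirconacyclopentane, and oxidation of both C–Zr bonds would give triol A2.
- In its favour: the trans C1/C5 pair would come directly from the zirconacycle, which is better than the chosen plan, where C5 is formed cis and must be inverted (step 9). The C4 carbinol is set before the key step by conventional asymmetric addition, so no photochemical enantiocontrol is needed (also better).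
- Against it here: one alkene is 1,1-disubstituted, and zirconocene couplings that create a quaternary carbon are sluggish. A2 contains ring A only, so C7–C9 must still be inserted between two near-equivalent primary alcohols, and C6 and C10 must then be set on a flexible ring.
- Comparison: the chosen plan obtains ring B and both oxygens from the cycloaddition–cleavage pair. Alternative 1 is the equal in stereocentres fixed by the key step and rests on a more conventional thermal mechanism, but is judged longer overall.

Alternative 2: The cuts are C1–C5 and C7–C8 in acyclic vinyldiazoketone A3. Rh2(DOSP)4 (catalyst enantiomer chosen for the alkene face that leads to A4) would form the C5 carbenoid, which cyclopropanates the C1=C10 alkene; the cis-divinylcyclopropane then undergoes a [3,3] shift (C7–C8 formed, C5–C10 broken) to dienone A4.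
- In its favour: both rings, quaternary C1 and the methyl-bearing C8 arise in one catalytic step, which is better in skeletal step economy. Enantiocontrol by a thermal dirhodium catalyst has broader precedent than asymmetric enone photocycloaddition (better). The C9=C10 alkene that the chosen route makes in steps 12 and 13 is already present.
- Against it here: an acceptor-only vinyl diazoketone is a less selective carbenoid precursor than a donor/acceptor diazoacetate and can close to a pyrazole. A4 has no oxygen at C6 or C10. The isopropyl carbinol would have to be made at a cross-conjugated C4 ketone next to trigonal C5, where facial bias is uncertain.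
- Comparison: the alternative is a concerted, stereospecific cascade; the chosen key step is a stepwise diradical process but delivers C6 and C10 at the ketone level and a rigid tricycle for C4. Total lengths are judged similar.

Alternative 3: The cut is C7–C8 at a late stage. (Ph3P)AuNTf2 in CH2Cl2/MeOH would activate the C8≡C9 alkyne of A5; the enol ether carbon C7 would attack C8 in a 7-endo-dig closure, and protodeauration would give ketone A6.
- In its favour: A6 has the full skeleton with C1, C4, C5 and C10 set and with the alkene and C6 carbonyl exactly where the epoxide and isovalerate go, so its endgame is shorter than that from 11 (better). The mild catalysis is the equal of the photoreaction in functional-group tolerance.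
- Against it here: the same carbon can close 6-exo-dig onto C9, and for an internal methyl alkyne neither mode is clearly preferred. Methanol can desilylate the enol ether. A5, with three contiguous ring stereocentres plus C10, needs a long preparation in which the key step gives no help.
- Comparison: the gold step forms one bond, one ring and no stereocentre; the photocycloaddition forms two bonds, the ring that becomes ring B, and C1. The chosen plan is shorter to the bicyclic core, the alternative shorter after it.

Key step: step 3

Remarks on the chemistry (assumptions):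
- Locants C1–C10 are those of the target core (ring A C1–C5, ring B C1, C5–C10; not von Baeyer numbers) and are kept for every intermediate; β is the face of the C1 methyl group.
- The enone is assumed to add to the alkene face remote from its methyl group (8α-methyl, 8β-H in 6); the C8 epimer is removed by chromatography at 6.
- The catalyst enantiomer in step 3 is the one whose aryl groups shield the enone face leading to ent-6; this is to be assigned by a test irradiation, and both antipodes are accessible.
- The bis(silyl) enediol ether 2 is not irradiated itself: a silyl enol ether would undergo conjugate addition and desilylation with the AlBr3-activated catalyst, and a later free cyclobutanol β to the C4 ketone would open by retro-aldol reaction.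

## Route

Step 1
Reactants: 1 dimethyl 3-methylpentanedioate
Product: 2 4-methyl-1,2-bis(trimethylsilyloxy)cyclopent-1-ene
Conditions: Na (4.2 equiv), Me3SiCl (4.5 equiv), toluene, reflux
Reagents that add atoms: chlorotrimethylsilane, C[Si](C)(C)Cl
Why: Acyloin condensation with silyl trapping: electron transfer from sodium couples the two ester carbons (the later C6–C10 bond) and Me3SiCl captures the enediolate and methoxide, which suppresses Claisen side reactions; no stereocentre is formed.

Step 2
Reactants: 2 4-methyl-1,2-bis(trimethylsilyloxy)cyclopent-1-ene
Product: 4 4-methylcyclopent-1-ene-1,2-diyl bis(2,2-dimethylpropanoate), via dilithium enediolate 3 (not isolated)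
Conditions: MeLi (2.1 equiv), THF, 0 °C to rt; then t-BuCOCl (2.3 equiv), DMPU, −78 °C to rt
Reagents that add atoms: pivaloyl chloride, CC(C)(C)C(=O)Cl
Why: Methyllithium cleaves both Si–O bonds (silyl enol ether to lithium enolate) and the hard oxygen centres of the tetrasubstituted enediolate are O-acylated by the hindered acid chloride. The dipivalate has no acidic α-hydrogen and should be inert to the Lewis acid, the bases and the Grignard reagent used later.

Step 3
Reactants: 4 4-methylcyclopent-1-ene-1,2-diyl bis(2,2-dimethylpropanoate); 5 3-methylcyclopent-2-en-1-one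
Product: 6 cis-anti-cis tricyclic keto dipivalate (C4 ketone; pivaloyloxy at C6 and C10; 1-methyl and 5-H cis; 8-methyl anti to the cyclobutane)
Conditions: 4 (5 equiv), (S)-3,3-bis(3,5-dimethylphenyl)-1-(2,4,6-trifluorophenyl)tetrahydro-1H,3H-pyrrolo[1,2-c][1,3,2]oxazaborole (50 mol%), AlBr3 (50 mol%), CH2Cl2, −75 °C, hν (366 nm)
Reagents that add atoms: none
Why: Proposed new method: enantioselective enone–alkene (2+2) photocycloaddition mediated by an AlBr3-activated chiral oxazaborolidine is the closest known reaction type (cyclohexenones with simple alkenes), whereas a 3-alkylcyclopentenone with a tetrasubstituted enediol diester is untested. Binding of the carbonyl oxygen of 5 to boron shifts its absorption to longer wavelength, so at 366 nm mainly the complex should be excited, and its triplet adds to the alkene to give a 1,4-diradical. After spin inversion, radical–radical combination closes the cyclobutane, the only ring formed (formal (2+2) closure through C1–C10 and C5–C6), and the enone β-carbon becomes quaternary C1. The aryl groups of the catalyst should shield one face of the bound enone, which fixes C1, and C5 follows because a five-membered ring can only be cis-fused to a cyclobutane. C6 and C10 are cis because both come from a ring alkene, the two five-membered rings should take the less crowded anti arrangement, and C8 is set by attack on the alkene face remote from its methyl group. The two alkene termini are equivalent, so no regiochemical question arises. An enol ester replaces silyl enol ether 2 because 2 would undergo Lewis-acid-promoted conjugate addition and desilylation, whereas 4 is a poor π-nucleophile with hindered carbonyl groups. The step needs high enantioface selectivity, which depends on a slow uncatalysed background reaction at this wavelength and temperature.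

Step 4
Reactants: 6 cis-anti-cis tricyclic keto dipivalate
Product: 7 enol triflate (C3=C4, 4-trifluoromethanesulfonyloxy)
Conditions: KN(SiMe3)2 (1.2 equiv), PhNTf2 (1.2 equiv), THF, −78 °C
Reagents that add atoms: N-phenylbis(trifluoromethanesulfonimide), O=S(=O)(N(c1ccccc1)S(=O)(=O)C(F)(F)F)C(F)(F)F
Why: Kinetic enolisation can only go towards C3, because C5 is a hindered cyclobutane methine whose enolate would be strained; O-triflation of the potassium enolate should give the enol triflate while C6 and C10 stay masked.

Step 5
Reactants: 7 enol triflate
Product: 8 4-isopropyl alkene (C3=C4) dipivalate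
Conditions: Fe(acac)3 (5 mol%), i-PrMgCl (1.5 equiv), THF/NMP, −30 °C
Reagents that add atoms: isopropylmagnesium chloride, CC(C)[Mg]Cl
Why: Iron-catalysed Kumada-type cross-coupling of an enol triflate with a secondary alkyl Grignard reagent; coupling by the low-valent iron species should outrun isomerisation of the isopropyl group, and the tertiary pivalates are too hindered to react at this temperature.

Step 6
Reactants: 8 4-isopropyl alkene dipivalate
Product: 9 3,4-epoxide with oxygen on the convex face (cis to 1-methyl and 5-H)
Conditions: mCPBA (1.3 equiv), NaHCO3, CH2Cl2, 0 °C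
Reagents that add atoms: 3-chloroperoxybenzoic acid, OOC(=O)c1cccc(Cl)c1
Why: Prilezhaev epoxidation from the convex face of the cis-fused bicyclo[3.2.0]heptene unit, the concave face being covered by the cyclobutane and its two acyloxy groups. This puts the C4 oxygen on the face of the C1 methyl group (4β-O), which direct isopropyl addition to ketone 6 from the same face would not do.

Step 7
Reactants: 9 3,4-epoxide dipivalate
Product: 10 tricyclic triol (4-hydroxy-4-isopropyl with OH on the convex face; cis-6,10-diol on the cyclobutane)
Conditions: LiEt3BH (8 equiv), THF, 0 to 50 °C; aq. NH4Cl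
Reagents that add atoms: none
Why: Hydride should open the trisubstituted epoxide by SN2 attack at the secondary carbon C3, leaving the tertiary C4 alcohol with its configuration, and the same reagent cleaves both pivalates reductively. The diol is thus freed only when no ketone is β to a cyclobutanol, so retro-aldol opening of C5–C6 is excluded.

Step 8
Reactants: 10 tricyclic triol
Product: 11 cis-fused 4β-hydroxy-4α-isopropyl-1β,8α-dimethyl-5β-H-decahydroazulene-6,10-dione
Conditions: Pb(OAc)4 (1.1 equiv), K2CO3, CH2Cl2, 0 °C
Reagents that add atoms: none
Why: Criegee glycol cleavage: the cis-1,2-diol on the strained cyclobutane should form the cyclic lead diester readily and fragment at C6–C10 to the two ketones, which opens ring B. The 1,3-related C4 alcohol is not a substrate and C1, C4 and C8 are untouched.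

Step 9
Reactants: 11 cis-fused hydroxy diketone
Product: 12 trans-fused 4β-hydroxy-4α-isopropyl-1β,8α-dimethyl-5α-H-decahydroazulene-6,10-dione
Conditions: DBU (0.5 equiv), toluene, 40 °C
Reagents that add atoms: none
Why: Base-mediated epimerisation through the C5(6) enol. In the cis-fused isomer the 4α-isopropyl group is pressed against ring B on the concave face, whereas the trans isomer puts C6 next to the small hydroxyl, to which its carbonyl can hydrogen-bond, so the equilibrium should favour 12. An amidine in an aprotic solvent avoids the alkoxide that would start retro-aldol cleavage.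

Step 10
Reactants: 12 trans-fused hydroxy diketone
Product: 13 4β,6α-dihydroxy-4α-isopropyl-1β,8α-dimethyl-5α-H-decahydroazulen-10-one
Conditions: Me4NBH(OAc)3 (5 equiv), MeCN/AcOH (1:1), −25 °C
Reagents that add atoms: none
Why: Evans–Saksena reduction: exchange of the reagent with the 4β-hydroxyl gives an alkoxyborohydride that delivers hydride internally to the β-face of the C6 carbonyl, which should give the 6α-alcohol (anti-1,3-diol). The C10 ketone has no hydroxyl within reach and is not reduced by this mild reagent.

Step 11
Reactants: 13 diol ketone
Product: 14 6α-(3-methylbutanoyloxy)-4β-hydroxy-4α-isopropyl-1β,8α-dimethyl-5α-H-decahydroazulen-10-one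
Conditions: i-BuCOCl (1.2 equiv), pyridine, DMAP (cat.), CH2Cl2, 0 °C
Reagents that add atoms: 3-methylbutanoyl chloride, CC(C)CC(=O)Cl
Why: Acylation of the secondary 6α-alcohol; the tertiary 4β-alcohol beside the isopropyl group should not react under these conditions.

Step 12
Reactants: 14 hydroxy keto ester
Product: 15 C9=C10 enol triflate (10-trifluoromethanesulfonyloxy) of 14
Conditions: KN(SiMe3)2 (2.2 equiv), PhNTf2 (1.2 equiv), THF, −78 °C
Reagents that add atoms: N-phenylbis(trifluoromethanesulfonimide), O=S(=O)(N(c1ccccc1)S(=O)(=O)C(F)(F)F)C(F)(F)F
Why: The C10 ketone can enolise only towards C9 because C1 is quaternary. One equivalent of base covers the tertiary hydroxyl, and the ketone α-hydrogens are more acidic than those of the ester, so O-triflation of the ketone enolate should give the enol triflate.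

Step 13
Reactants: 15 enol triflate
Product: 16 C9=C10 alkene: 6α-(3-methylbutanoyloxy)-4α-isopropyl-1β,8α-dimethyl-5α-H-octahydroazulen-4β-ol
Conditions: Pd(OAc)2 (5 mol%), PPh3 (10 mol%), HCO2H, n-Bu3N, DMF, 60 °C
Reagents that add atoms: none
Why: Palladium-catalysed hydrogenolysis of an enol triflate with formate (oxidative addition to zerovalent palladium, formate exchange, decarboxylation, reductive elimination). The C10 oxygen is removed so that it can be returned on the α-face by an electrophilic reagent; ester and tertiary alcohol are inert.

Step 14
Reactants: 16 C9=C10 alkene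
Product: 17 9α,10α-epoxide of 16
Conditions: mCPBA (1.3 equiv), NaHCO3, CH2Cl2, 0 °C
Reagents that add atoms: 3-chloroperoxybenzoic acid, OOC(=O)c1cccc(Cl)c1
Why: Prilezhaev epoxidation: in the chair-like cycloheptene the C1 methyl group is axial next to C10 and covers the β-face, so the peracid should attack from the α-face. This sets the C10–O bond trans to the methyl group, which hydride reduction of a C10 ketone (attack anti to the same methyl) should not do.

Step 15
Reactants: 17 9α,10α-epoxide
Product: 20 10α-hydroxy C8=C9 alkene: 6α-(3-methylbutanoyloxy)-4α-isopropyl-1β,8-dimethyl-5α-H-octahydroazulene-4β,10α-diol, via hydroxy selenide 18 (not isolated), via selenoxide 19 (not isolated)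
Conditions: (PhSe)2 (0.6 equiv), NaBH4, EtOH, 60 °C; then THF, H2O2 (30%), pyridine, 0 °C to rt
Reagents that add atoms: none
Why: Selenolate should open the epoxide at C9 from the β-face, C10 being neopentyl. The derived selenoxide undergoes syn elimination away from the carbinol carbon towards the only other syn hydrogen, 8β-H, which moves the double bond to C8=C9 and leaves the 10α-alcohol (epoxide to allylic alcohol transposition). The 8α-methyl configuration from step 3 is what supplies this syn hydrogen.

Step 16
Reactants: 20 allylic alcohol
Product: 21 8α,9α-epoxy-10α-ol: 6α-(3-methylbutanoyloxy)-8α,9α-epoxy-4α-isopropyl-1β,8β-dimethyl-5α-H-decahydroazulene-4β,10α-diol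
Conditions: VO(acac)2 (5 mol%), t-BuOOH (1.5 equiv), CH2Cl2, 0 °C to rt
Reagents that add atoms: tert-butyl hydroperoxide, CC(C)(C)OO
Why: Hydroxyl-directed epoxidation: the allylic 10α-alkoxide bound to the vanadium alkylperoxide complex delivers oxygen to the same face of the trisubstituted alkene, which should give the cis-epoxy alcohol and set C8 and C9.

Step 17
Reactants: 21 epoxy diol
Product: 22 target, 10α-acetoxy-8α,9α-epoxy-4β-hydroxy-4α-isopropyl-1β,8β-dimethyl-6α-(3-methylbutanoyloxy)-5α-H-decahydroazulene
Conditions: Ac2O, pyridine, DMAP (cat.), CH2Cl2, rt
Reagents that add atoms: acetic anhydride, CC(=O)OC(C)=O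
Why: DMAP-catalysed acetylation of the secondary 10α-alcohol; the hindered tertiary 4β-alcohol should stay free, and the mildly basic conditions spare the epoxide and the isovalerate.

## Compound list

1 | dimethyl 3-methylpentanedioate | COC(=O)CC(C)CC(=O)OC | starting material
2 | 4-methyl-1,2-bis(trimethylsilyloxy)cyclopent-1-ene | CC1CC(O[Si](C)(C)C)=C(O[Si](C)(C)C)C1 | intermediate
3 | dilithium 4-methylcyclopent-1-ene-1,2-diolate | CC1CC([O-])=C([O-])C1.[Li+].[Li+] | intermediate (not isolated)
4 | 4-methylcyclopent-1-ene-1,2-diyl bis(2,2-dimethylpropanoate) | CC1CC(OC(=O)C(C)(C)C)=C(OC(=O)C(C)(C)C)C1 | intermediate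
5 | 3-methylcyclopent-2-en-1-one | CC1=CC(=O)CC1 | starting material
6 | cis-anti-cis 6,9-dimethyl-3-oxotricyclo[5.3.0.0(2,6)]decane-1,7-diyl bis(2,2-dimethylpropanoate) (target locants: C4 ketone, 6,10-bis(pivaloyloxy), 1-Me and 5-H cis, 8-Me anti to the cyclobutane) | CC(C)(C)C(=O)O[C@]12C[C@H](C)C[C@@]1(OC(=O)C(C)(C)C)[C@@H]3C(=O)CC[C@]23C | intermediate
7 | C3=C4 enol triflate of 6 (4-trifluoromethanesulfonyloxy) | CC(C)(C)C(=O)O[C@]12C[C@H](C)C[C@@]1(OC(=O)C(C)(C)C)[C@@H]3C(OS(=O)(=O)C(F)(F)F)=CC[C@]23C | intermediate
8 | 4-isopropyl C3=C4 alkene, 6,10-dipivalate | CC(C)(C)C(=O)O[C@]12C[C@H](C)C[C@@]1(OC(=O)C(C)(C)C)[C@@H]3C(C(C)C)=CC[C@]23C | intermediate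
9 | 3,4-epoxide of 8, oxygen on the convex face (cis to 1-Me and 5-H) | CC(C)(C)C(=O)O[C@]12C[C@H](C)C[C@@]1(OC(=O)C(C)(C)C)[C@@H]3[C@@]4(C(C)C)O[C@H]4C[C@]23C | intermediate
10 | tricyclic triol: 4-isopropyl-1,8-dimethyl tricycle with 4-OH (cis to 1-Me and 5-H) and cis-6,10-diol | O[C@]12C[C@H](C)C[C@@]1(O)[C@@H]3[C@](O)(C(C)C)CC[C@]23C | intermediate
11 | cis-fused 4β-hydroxy-4α-isopropyl-1β,8α-dimethyl-5β-H-decahydroazulene-6,10-dione | O=C1C[C@H](C)CC(=O)[C@H]2[C@]1(C)CC[C@@]2(O)C(C)C | intermediate
12 | trans-fused 4β-hydroxy-4α-isopropyl-1β,8α-dimethyl-5α-H-decahydroazulene-6,10-dione | O=C1C[C@H](C)CC(=O)[C@@H]2[C@]1(C)CC[C@@]2(O)C(C)C | intermediate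
13 | 4β,6α-dihydroxy-4α-isopropyl-1β,8α-dimethyl-5α-H-decahydroazulen-10-one | O=C1C[C@H](C)C[C@H](O)[C@@H]2[C@]1(C)CC[C@@]2(O)C(C)C | intermediate
14 | 6α-(3-methylbutanoyloxy)-4β-hydroxy-4α-isopropyl-1β,8α-dimethyl-5α-H-decahydroazulen-10-one | O=C1C[C@H](C)C[C@H](OC(=O)CC(C)C)[C@@H]2[C@]1(C)CC[C@@]2(O)C(C)C | intermediate
15 | C9=C10 enol triflate of 14 | FC(F)(F)S(=O)(=O)OC1=C[C@H](C)C[C@H](OC(=O)CC(C)C)[C@@H]2[C@]1(C)CC[C@@]2(O)C(C)C | intermediate
16 | C9=C10 alkene: 6α-(3-methylbutanoyloxy)-4α-isopropyl-1β,8α-dimethyl-5α-H-octahydroazulen-4β-ol | C1=C[C@H](C)C[C@H](OC(=O)CC(C)C)[C@@H]2[C@]1(C)CC[C@@]2(O)C(C)C | intermediate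
17 | 9α,10α-epoxide of 16 | O1[C@@H]2[C@H]1[C@H](C)C[C@H](OC(=O)CC(C)C)[C@@H]3[C@]2(C)CC[C@@]3(O)C(C)C | intermediate
18 | 9β-phenylselanyl-10α-ol (hydroxy selenide) | O[C@@H]1[C@@H]([Se]c3ccccc3)[C@H](C)C[C@H](OC(=O)CC(C)C)[C@@H]2[C@]1(C)CC[C@@]2(O)C(C)C | intermediate (not isolated)
19 | selenoxide of 18 | O[C@@H]1[C@@H]([Se](=O)c3ccccc3)[C@H](C)C[C@H](OC(=O)CC(C)C)[C@@H]2[C@]1(C)CC[C@@]2(O)C(C)C | intermediate (not isolated)
20 | 10α-hydroxy C8=C9 alkene: 6α-(3-methylbutanoyloxy)-4α-isopropyl-1β,8-dimethyl-5α-H-octahydroazulene-4β,10α-diol | O[C@@H]1C=C(C)C[C@H](OC(=O)CC(C)C)[C@@H]2[C@]1(C)CC[C@@]2(O)C(C)C | intermediate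
21 | 8α,9α-epoxy-6α-(3-methylbutanoyloxy)-4α-isopropyl-1β,8β-dimethyl-5α-H-decahydroazulene-4β,10α-diol | O[C@@H]1[C@@H]2O[C@]2(C)C[C@H](OC(=O)CC(C)C)[C@@H]2[C@]1(C)CC[C@@]2(O)C(C)C | intermediate
22 | CNP0137153.1: 10α-acetoxy-8α,9α-epoxy-4β-hydroxy-4α-isopropyl-1β,8β-dimethyl-6α-(3-methylbutanoyloxy)-5α-H-decahydroazulene | CC(=O)O[C@@H]1[C@@H]2O[C@]2(C)C[C@H](OC(=O)CC(C)C)[C@@H]2[C@]1(C)CC[C@@]2(O)C(C)C | target

## Step count and least certain steps

Total step count: 17. Longest linear sequence: 17 steps (1 to 22; 5 enters at step 3).

Step 3 (key step, the only one that carries the label). The enantioface selection may be eroded by reaction of uncomplexed 5, the hindered alkene may add slowly so that enone dimerisation competes, the Lewis acid may induce acyl migration in 4, and face selection at the alkene may be poor (C8 epimers). The fallback uses known chemistry and runs from 4 and 5 back to 6.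
- Direct irradiation without Lewis acid (λ ≥ 350 nm, CH2Cl2, 4 in excess) should give the racemic cis-anti-cis keto dipivalate F1.
- NaBH4 in MeOH should reduce it from the convex face to the racemic endo alcohol F2.
- Lipase from Burkholderia cepacia with vinyl acetate in t-BuOMe resolves F2; by the empirical size rule for secondary alcohols the enantiomer with the configuration of 6 should be acetylated, giving acetate F3.
- After separation, K2CO3 in MeOH should free the enantiopure alcohol F4 (the tertiary pivalates are inert), and Dess–Martin periodinane oxidises it to 6. If the enzyme prefers the other enantiomer, the unreacted alcohol is F4 itself.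

Step 9. Proton abstraction at the hindered C5 may be slow, the tertiary aldol may cleave by retro-aldol reaction or dehydrate, and the equilibrium may not lie fully on the trans side. The fallback runs from 11 to 12.
- Et3SiOTf and 2,6-lutidine (CH2Cl2, −78 °C) should give the cis-fused 4-triethylsilyl ether F5.
- With the hydroxyl blocked, NaOMe in MeOH can be used to equilibrate it to the trans-fused silyl ether F6.
- HF·pyridine in THF then returns 12.

Step 14. Face selection in the epoxidation may be poor if ring B is not chair-like or if the free 4β-hydroxyl steers the peracid, which would scramble C10. The fallback runs from 14 to 20 and relies on reagent control instead.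
- Me3SiOTf and Et3N should give the bis-silylated enol ether F7 (C9=C10–OSiMe3, 4-OSiMe3).
- Saegusa–Ito oxidation with Pd(OAc)2 in MeCN should give enone F8 (C10 ketone, C8=C9).
- Corey–Bakshi–Shibata reduction, using the enantiomer of 1-methyl-3,3-diphenyltetrahydro-1H,3H-pyrrolo[1,2-c][1,3,2]oxazaborole that delivers hydride to the β-face, with catecholborane, should give the 10α-allylic alcohol silyl ether F9.
- Citric acid in MeOH removes the silyl group to give 20.

Step 7. Hydride must reach C3 from the concave side under the cyclobutane substituents, so opening may be slow or incomplete, and pivalate cleavage may stall. The fallback runs from 8 to 10 and avoids the epoxide.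
- Mukaiyama hydration of 8 (Co(acac)2, PhSiH3, O2, i-PrOH) should add hydrogen at C3 and trap the C4 radical with oxygen on the convex face, giving the tertiary alcohol dipivalate F10.
- LiAlH4 in THF then removes both pivalates to give 10.

## Further compounds

F1 | step 3 | racemic cis-anti-cis tricyclic keto dipivalate (both enantiomers of 6) | CC(C)(C)C(=O)O[C@]12C[C@H](C)C[C@@]1(OC(=O)C(C)(C)C)[C@@H]3C(=O)CC[C@]23C.CC(C)(C)C(=O)O[C@@]12C[C@@H](C)C[C@]1(OC(=O)C(C)(C)C)[C@H]3C(=O)CC[C@@]23C
F2 | step 3 | racemic endo C4 alcohol of F1 (OH on the concave face) | CC(C)(C)C(=O)O[C@]12C[C@H](C)C[C@@]1(OC(=O)C(C)(C)C)[C@@H]3[C@H](O)CC[C@]23C.CC(C)(C)C(=O)O[C@@]12C[C@@H](C)C[C@]1(OC(=O)C(C)(C)C)[C@H]3[C@@H](O)CC[C@@]23C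
F3 | step 3 | C4 acetate of the enantiomer configured as 6 | CC(C)(C)C(=O)O[C@]12C[C@H](C)C[C@@]1(OC(=O)C(C)(C)C)[C@@H]3[C@H](OC(C)=O)CC[C@]23C
F4 | step 3 | enantiopure endo C4 alcohol configured as 6 | CC(C)(C)C(=O)O[C@]12C[C@H](C)C[C@@]1(OC(=O)C(C)(C)C)[C@@H]3[C@H](O)CC[C@]23C
F5 | step 9 | cis-fused 4β-triethylsilyloxy-4α-isopropyl-1β,8α-dimethyl-5β-H-decahydroazulene-6,10-dione | O=C1C[C@H](C)CC(=O)[C@H]2[C@]1(C)CC[C@@]2(O[Si](CC)(CC)CC)C(C)C
F6 | step 9 | trans-fused 4β-triethylsilyloxy-4α-isopropyl-1β,8α-dimethyl-5α-H-decahydroazulene-6,10-dione | O=C1C[C@H](C)CC(=O)[C@@H]2[C@]1(C)CC[C@@]2(O[Si](CC)(CC)CC)C(C)C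
F7 | step 14 | C9=C10 trimethylsilyl enol ether of 14 with 4-trimethylsilyloxy | C[Si](C)(C)OC1=C[C@H](C)C[C@H](OC(=O)CC(C)C)[C@@H]2[C@]1(C)CC[C@@]2(O[Si](C)(C)C)C(C)C
F8 | step 14 | C8=C9 enone (C10 ketone), 6α-isovalerate, 4β-trimethylsilyloxy | O=C1C=C(C)C[C@H](OC(=O)CC(C)C)[C@@H]2[C@]1(C)CC[C@@]2(O[Si](C)(C)C)C(C)C
F9 | step 14 | 10α-hydroxy C8=C9 alkene, 6α-isovalerate, 4β-trimethylsilyloxy | O[C@@H]1C=C(C)C[C@H](OC(=O)CC(C)C)[C@@H]2[C@]1(C)CC[C@@]2(O[Si](C)(C)C)C(C)C
F10 | step 7 | tricyclic 4-hydroxy-4-isopropyl 6,10-dipivalate (4-OH on the convex face) | CC(C)(C)C(=O)O[C@]12C[C@H](C)C[C@@]1(OC(=O)C(C)(C)C)[C@@H]3[C@](O)(C(C)C)CC[C@]23C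
A1 | alternative 1 | (3R)-6-methyl-3-(propan-2-yl)hepta-1,6-dien-3-ol | C=C[C@](O)(C(C)C)CCC(C)=C
A2 | alternative 1 | 2,3-bis(hydroxymethyl)-3-methyl-1-(propan-2-yl)cyclopentan-1-ol configured as C4, C5 and C1 of the target | OC[C@@]1(C)CC[C@@](O)(C(C)C)[C@@H]1CO
A3 | alternative 2 | (7E,9E)-3-diazo-7-methylundeca-1,7,9-trien-4-one | C=CC(=[N+]=[N-])C(=O)CC/C(C)=C/C=C/C
A4 | alternative 2 | bicyclic dienone (target locants: C4 ketone, C5=C6, C9=C10, 1,8-dimethyl) | C[C@H]1C=C[C@@]2(C)CCC(=O)C2=CC1
A5 | alternative 3 | cyclopentane with 5-[1-(tert-butyldimethylsilyloxy)vinyl], 4-triethylsilyloxy-4-isopropyl, 1-methyl and 1-[1-(tert-butyldimethylsilyloxy)but-2-ynyl] groups | CC(C)(C)[Si](C)(C)O[C@H](C#CC)[C@@]1(C)CC[C@@](O[Si](CC)(CC)CC)(C(C)C)[C@@H]1C(=C)O[Si](C)(C)C(C)(C)C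
A6 | alternative 3 | bicyclic C6 ketone with C8=C9, 10α-tert-butyldimethylsilyloxy and 4β-triethylsilyloxy | CC(C)(C)[Si](C)(C)O[C@@H]1C=C(C)CC(=O)[C@@H]2[C@]1(C)CC[C@@]2(O[Si](CC)(CC)CC)C(C)C
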